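**Retrosynthetic overview**

1. Target 31 ⇐ 30 ⇐ 27 ⇐ 26: late PMB removal at O15, angeloylation at O8 and C8–OH-directed epoxidation. The cis C1–C10 oxirane is treated as the oxide of a (Z)-C1=C10 alkene.
2. 26 ⇐ 24: the ten-membered carbocycle (ring A) is closed at C9–C10 by intramolecular B-alkyl Suzuki–Miyaura coupling of a C9 pinacol boronate with a (Z)-C10 alkenyl iodide.
3. Enabling feature: C9 is a CH2 between the oxygenated C8 and the oxirane carbon C10, so C9 can carry boron next to a preset C8 stereocentre. The cis-fused γ-lactone (ring B, C6–C7), the (Z)-C4=C5 alkene and the cis C2–C3 oxirane fold the chain so that C9 lies next to C10.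
4. 24 ⇐ 13 + 22: lactone ring B by syn-selective indium Barbier allylation/lactonisation (C6–C7 bond) of enal fragment 1 (C1–C6, C10, C14, C15) with bromide fragment 2 (C7–C9, C11–C13).
5. Ring order: C2–C3 oxirane (asymmetric epoxidation) → lactone ring B → carbocycle ring A → C1–C10 oxirane.

Key step: step 18

Remark: germacrane-type locants are assumed throughout (ring carbons C1–C10, C6 = lactone carbinol carbon, C8 = acyloxy carbon, C11–C13 = acrylate unit, C14 = methyl on C10, C15 = CH2OH on C4); in these locants the target is (1R,2S,3S,4Z,6S,7R,8R,10S).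

**Route**

Step 1
Reactants: 1 but-2-yne-1,4-diol
Product: 2 4-[(4-methoxybenzyl)oxy]but-2-yn-1-ol
Conditions: 1 (3 equiv), NaH (1 equiv), THF/DMF, 0 °C; 4-methoxybenzyl chloride (1 equiv), Bu4NI (cat.), rt
Reagents that add atoms: 4-methoxybenzyl chloride COc1ccc(CCl)cc1
Why: Williamson ether synthesis; the excess of the symmetrical diol favours the mono-ether.

Step 2
Reactants: 2 4-[(4-methoxybenzyl)oxy]but-2-yn-1-ol
Product: 4 (Z)-3-iodo-4-[(4-methoxybenzyl)oxy]but-2-en-1-ol, via sodium alkenylaluminate 3 (not isolated)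
Conditions: NaAlH2(OCH2CH2OCH3)2, THF, 0 °C → rt; then I2, THF, −78 → 0 °C
Reagents that add atoms: iodine II
Why: Hydroxyl-directed trans-hydroalumination of the propargylic alcohol puts hydride on C5 and aluminium on C4 in a five-membered alkoxyalanate, and iodinolysis with retention gives the iodide on C4 cis to C6.

Step 3
Reactants: 4 (Z)-3-iodo-4-[(4-methoxybenzyl)oxy]but-2-en-1-ol
Product: 5 tert-butyl{[(Z)-3-iodo-4-[(4-methoxybenzyl)oxy]but-2-en-1-yl]oxy}dimethylsilane
Conditions: t-BuMe2SiCl, imidazole, CH2Cl2, 0 °C → rt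
Reagents that add atoms: tert-butyldimethylsilyl chloride CC(C)(C)[Si](C)(C)Cl
Why: Standard silylation of the primary allylic alcohol, which masks O6 until the enal is needed.

Step 4
Reactants: 5 silyl ether of the Z-iodoalkene; 6 prop-2-yn-1-ol
Product: 7 (E)-6-[(tert-butyldimethylsilyl)oxy]-4-{[(4-methoxybenzyl)oxy]methyl}hex-4-en-2-yn-1-ol (C3 cis to C6)
Conditions: PdCl2(PPh3)2 (3 mol %), CuI (6 mol %), Et3N, THF, rt
Reagents that add atoms: none
Why: Sonogashira coupling proceeds with retention of the alkenyl iodide geometry, so C3 ends up cis to C6 across C4=C5.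

Step 5
Reactants: 7 enynol
Product: 8 (2Z,4E)-6-[(tert-butyldimethylsilyl)oxy]-4-{[(4-methoxybenzyl)oxy]methyl}hexa-2,4-dien-1-ol
Conditions: Zn dust activated with Cu(OAc)2 and AgNO3, MeOH/H2O 1:1, 40 °C
Reagents that add atoms: none
Why: Boland reduction semi-reduces the conjugated propargylic alkyne cis-selectively without over-reduction, giving the (Z)-C2=C3 alkene.

Step 6
Reactants: 8 (2Z,4E)-dienol
Product: 9 [(2R,3S)-3-{(Z)-4-[(tert-butyldimethylsilyl)oxy]-1-[(4-methoxybenzyl)oxy]but-2-en-2-yl}oxiran-2-yl]methanol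
Conditions: Ti(OiPr)4 (1 equiv), D-(−)-diethyl tartrate (1.2 equiv), t-BuOOH, 4 Å molecular sieves, CH2Cl2, −20 °C
Reagents that add atoms: tert-butyl hydroperoxide CC(C)(C)OO
Why: Sharpless asymmetric epoxidation acts only on C2=C3, the one alkene with a free allylic hydroxyl, and the D-(−)-tartrate ligand delivers oxygen to the face that gives the (2R,3S) cis-oxirane; Z-allylic alcohols react slowly and the minor enantiomer is removed later as a diastereomer at 24.

Step 7
Reactants: 9 cis-epoxy alcohol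
Product: 10 (2S,3S)-3-{(Z)-4-[(tert-butyldimethylsilyl)oxy]-1-[(4-methoxybenzyl)oxy]but-2-en-2-yl}oxirane-2-carbaldehyde
Conditions: Dess–Martin periodinane, NaHCO3, CH2Cl2, 0 °C
Reagents that add atoms: none
Why: Buffered Dess–Martin oxidation gives the cis-epoxy aldehyde without epimerisation at C2; the aldehyde is used at once.

Step 8
Reactants: 10 cis-epoxy aldehyde
Product: 11 tert-butyl{[(Z)-3-{(2S,3R)-3-[(Z)-2-iodoprop-1-en-1-yl]oxiran-2-yl}-4-[(4-methoxybenzyl)oxy]but-2-en-1-yl]oxy}dimethylsilane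
Conditions: ethyltriphenylphosphonium iodide, n-BuLi, THF, 0 °C; I2, −78 °C; NaN(SiMe3)2, −78 → −20 °C; then 10, −78 °C
Reagents that add atoms: ethyltriphenylphosphonium iodide CC[P+](c1ccccc1)(c1ccccc1)c1ccccc1.[I-]; iodine II
Why: Stork–Zhao-type Wittig reaction of the α-iodoethylidene ylide is kinetically Z-selective, placing iodine on C10 cis to C2, and the low temperature limits epimerisation of the aldehyde.

Step 9
Reactants: 11 silyl ether
Product: 12 (Z)-3-{(2S,3R)-3-[(Z)-2-iodoprop-1-en-1-yl]oxiran-2-yl}-4-[(4-methoxybenzyl)oxy]but-2-en-1-ol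
Conditions: Bu4NF, AcOH (1:1), THF, 0 °C
Reagents that add atoms: none
Why: Fluoride cleaves the primary silyl ether, and the acetic acid buffer keeps O6 protonated so that it does not open the cis-disposed C2–C3 oxirane.

Step 10
Reactants: 12 allylic alcohol
Product: 13 (Z)-3-{(2S,3R)-3-[(Z)-2-iodoprop-1-en-1-yl]oxiran-2-yl}-4-[(4-methoxybenzyl)oxy]but-2-enal (fragment 1)
Conditions: Dess–Martin periodinane, NaHCO3, CH2Cl2, 0 °C
Reagents that add atoms: none
Why: Neutral Dess–Martin oxidation of the allylic alcohol gives the Z-enal without isomerising the C4=C5 bond.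

Step 11
Reactants: 14 (S)-but-3-ene-1,2-diol
Product: 15 (S)-1-iodobut-3-en-2-ol
Conditions: I2, PPh3, imidazole, CH2Cl2, 0 °C
Reagents that add atoms: iodine II
Why: Appel-type iodination is selective for the primary hydroxyl of a 1,2-diol and leaves the C8 stereocentre untouched.

Step 12
Reactants: 15 (S)-1-iodobut-3-en-2-ol
Product: 16 (S)-triethyl[(1-iodobut-3-en-2-yl)oxy]silane
Conditions: Et3SiOTf, 2,6-lutidine, CH2Cl2, −78 °C
Reagents that add atoms: triethylsilyl trifluoromethanesulfonate CC[Si](CC)(CC)OS(=O)(=O)C(F)(F)F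
Why: Fast low-temperature silylation protects O8 as a bulky, non-chelating ether before the iodohydrin can close to an oxirane.

Step 13
Reactants: 16 iodide
Product: 17 (R)-triethyl{[1-(4,4,5,5-tetramethyl-1,3,2-dioxaborolan-2-yl)but-3-en-2-yl]oxy}silane
Conditions: B2pin2, CuI (10 mol %), PPh3, LiOMe, DMF, rt
Reagents that add atoms: bis(pinacolato)diboron CC1(C)OB(OC1(C)C)B1OC(C)(C)C(C)(C)O1
Why: Copper-catalysed borylation of the primary alkyl iodide installs the C9–B bond without touching the C8 stereocentre (the descriptor changes only through priorities).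

Step 14
Reactants: 17 alkenyl boronate
Product: 19 (R)-3-(4,4,5,5-tetramethyl-1,3,2-dioxaborolan-2-yl)-2-[(triethylsilyl)oxy]propanal, via secondary ozonide 18 (not isolated)
Conditions: O3, CH2Cl2, −78 °C; then PPh3, −78 °C → rt
Reagents that add atoms: ozone [O-][O+]=O
Why: Ozonolysis with reductive work-up cleaves the terminal alkene to the C7 aldehyde, and the pinacol boronate is inert to ozone at low temperature.

Step 15
Reactants: 19 aldehyde; 20 methyl acrylate
Product: 21 methyl (4R)-3-hydroxy-2-methylidene-5-(4,4,5,5-tetramethyl-1,3,2-dioxaborolan-2-yl)-4-[(triethylsilyl)oxy]pentanoate (mixture of C3 epimers)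
Conditions: DABCO (1 equiv), methyl acrylate (5 equiv, neat), rt, several days
Reagents that add atoms: none
Why: Morita–Baylis–Hillman reaction of the activated α-silyloxy aldehyde joins C7 to C11; the new carbinol centre is removed in the next step, so its configuration is irrelevant.

Step 16
Reactants: 21 Baylis–Hillman adduct
Product: 22 methyl (2Z,4R)-2-(bromomethyl)-5-(4,4,5,5-tetramethyl-1,3,2-dioxaborolan-2-yl)-4-[(triethylsilyl)oxy]pent-2-enoate (fragment 2)
Conditions: N-bromosuccinimide, Me2S, CH2Cl2, 0 °C → rt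
Reagents that add atoms: N-bromosuccinimide BrN1C(=O)CCC1=O
Why: Activation of the carbinol as an alkoxysulfonium ion and SN2′ attack of bromide give the transposed allylic bromide with C8 cis to CH2Br.

Step 17
Reactants: 13 enal (fragment 1); 22 allylic bromide (fragment 2)
Product: 24 cis-fused α-methylene-γ-butyrolactone (4S,5S; C8 1R) carrying the C9 boronate and the Z-alkenyl iodide, via hydroxy ester 23 (not isolated)
Conditions: In powder, THF/H2O 3:1, rt; then 2-hydroxypyridine (0.2 equiv), PhMe, 60 °C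
Reagents that add atoms: none
Why: Indium-mediated Barbier allylation (γ-attack) through a chair-like six-membered transition state gives the syn C6/C7 adduct from the (Z)-bromide, the aldehyde adding to C7 anti to the C8–C9 bond with H8 eclipsing the alkene and the non-chelating silyloxy group outside (Felkin-type control by C8), and neutral 2-hydroxypyridine-catalysed lactonisation then closes ring B without acid that would let O6 open the C2–C3 oxirane; minor diastereomers are separated here.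

Step 18
Reactants: 24 seco boronate/alkenyl iodide
Product: 25 (1(10)Z,2R,3S,4Z,6S,7S,8R)-2,3-epoxy-15-[(4-methoxybenzyl)oxy]-8-[(triethylsilyl)oxy]germacra-1(10),4,11(13)-trien-12,6-olide
Conditions: PdCl2(dppf) (20 mol %), AsPh3 (40 mol %), Tl2CO3 (3 equiv), THF/DMF/H2O 6:3:1, 2 mM (slow addition of 24), 50 °C
Reagents that add atoms: none
Why: Stereoretentive oxidative addition of the C10–I bond to zerovalent palladium, transmetallation of the thallium-carbonate-activated primary C9 boronate and reductive elimination from an eleven-membered palladacycle form the C9–C10 bond and with it the ten-membered carbocycle (ring A). The closest known reaction type is the B-alkyl Suzuki–Miyaura macrocyclisation, run here with a β-silyloxy alkyl pinacol boronate under thallium-base acceleration. Ring A closes in the endo sense with respect to the alkenyl unit, so C1=C10 becomes an endocyclic Z double bond. No stereocentre is created; the Z geometry of the alkenyl iodide is transferred unchanged and later dictates the cis C1–C10 oxirane. The step needs cyclisation to outrun oligomerisation and C–I insertion to outrun ionisation of the allylic C2–C3 oxirane: high dilution plus the fold imposed by the cis-fused lactone, the Z-C4=C5 alkene, the cis C2–C3 oxirane and the Z-iodoalkene bring C9 next to C10, and an alkenyl iodide reacts with palladium far faster than a trisubstituted allylic oxirane. β-Hydride and β-silyloxy elimination at C9 are suppressed by the wide-bite-angle dppf ligand, which speeds reductive elimination.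

Step 19
Reactants: 25 macrocyclic silyl ether
Product: 26 (1(10)Z,2R,3S,4Z,6S,7R,8R)-2,3-epoxy-8-hydroxy-15-[(4-methoxybenzyl)oxy]germacra-1(10),4,11(13)-trien-12,6-olide
Conditions: HF·pyridine, pyridine, THF, 0 °C
Reagents that add atoms: none
Why: Buffered fluoride removes the secondary triethylsilyl ether under near-neutral conditions that spare the oxirane, the lactone and the PMB ether.

Step 20
Reactants: 26 homoallylic alcohol
Product: 27 (1R,2S,3S,4Z,6S,7R,8R,10S)-1,10:2,3-diepoxy-8-hydroxy-15-[(4-methoxybenzyl)oxy]germacra-4,11(13)-dien-12,6-olide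
Conditions: VO(acac)2 (5 mol %), t-BuOOH (1.5 equiv), CH2Cl2, 0 °C → rt
Reagents that add atoms: tert-butyl hydroperoxide CC(C)(C)OO
Why: Vanadium-catalysed hydroxyl-directed epoxidation delivers oxygen from the vanadate ester of the homoallylic C8–OH to C1=C10 on the face syn to O8 (anti to the C2–C3 oxirane oxygen), setting C1 (R) and C10 (S) as a cis-oxirane, while C4=C5 and the acrylate have no hydroxyl in reach and are electron-poor.

Step 21
Reactants: 27 diepoxy alcohol; 28 angelic acid [(Z)-2-methylbut-2-enoic acid]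
Product: 30 (1R,2S,3S,4Z,6S,7R,8R,10S)-8-angeloyloxy-1,10:2,3-diepoxy-15-[(4-methoxybenzyl)oxy]germacra-4,11(13)-dien-12,6-olide, via mixed anhydride 29 (not isolated)
Conditions: 28, 2,4,6-Cl3C6H2COCl, Et3N, PhMe, rt; then 27, PhMe, 80 °C (no DMAP)
Reagents that add atoms: none
Why: Yamaguchi-type esterification through the 2,4,6-trichlorobenzoic mixed anhydride acylates the secondary C8–OH at the less hindered angeloyl carbonyl, and omitting a nucleophilic catalyst avoids Z→E isomerisation to the tiglate.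

Step 22
Reactants: 30 PMB ether
Product: 31 (1R,2S,3S,4Z,6S,7R,8R,10S)-8-angeloyloxy-1,10:2,3-diepoxy-15-hydroxygermacra-4,11(13)-dien-12,6-olide (target, CNP0157626.1)
Conditions: DDQ (1.5 equiv), CH2Cl2/pH 7 phosphate buffer 10:1, 0 °C
Reagents that add atoms: none
Why: Oxidative cleavage of the 4-methoxybenzyl ether under buffered neutral conditions frees the C15 hydroxyl without touching the oxiranes, the angelate or the α-methylene lactone.

**Compound list**

1 | but-2-yne-1,4-diol | OCC#CCO | starting material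
2 | 4-[(4-methoxybenzyl)oxy]but-2-yn-1-ol | OCC#CCOCc1ccc(OC)cc1 | intermediate
3 | sodium 2,2-bis(2-methoxyethoxy)-3-{[(4-methoxybenzyl)oxy]methyl}-2,5-dihydro-1,2-oxaluminol-2-uide (cyclic alkenylalanate) | [Na+].COCCO[Al-]1(OCCOC)OCC=C1COCc2ccc(OC)cc2 | intermediate
4 | (Z)-3-iodo-4-[(4-methoxybenzyl)oxy]but-2-en-1-ol | OC/C=C(\I)COCc1ccc(OC)cc1 | intermediate
5 | tert-butyl{[(Z)-3-iodo-4-[(4-methoxybenzyl)oxy]but-2-en-1-yl]oxy}dimethylsilane | CC(C)(C)[Si](C)(C)OC/C=C(\I)COCc1ccc(OC)cc1 | intermediate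
6 | prop-2-yn-1-ol | C#CCO | starting material
7 | (E)-6-[(tert-butyldimethylsilyl)oxy]-4-{[(4-methoxybenzyl)oxy]methyl}hex-4-en-2-yn-1-ol | OCC#C/C(COCc1ccc(OC)cc1)=C\CO[Si](C)(C)C(C)(C)C | intermediate
8 | (2Z,4E)-6-[(tert-butyldimethylsilyl)oxy]-4-{[(4-methoxybenzyl)oxy]methyl}hexa-2,4-dien-1-ol | OC/C=C\C(COCc1ccc(OC)cc1)=C/CO[Si](C)(C)C(C)(C)C | intermediate
9 | [(2R,3S)-3-{(Z)-4-[(tert-butyldimethylsilyl)oxy]-1-[(4-methoxybenzyl)oxy]but-2-en-2-yl}oxiran-2-yl]methanol | OC[C@H]1O[C@H]1/C(COCc2ccc(OC)cc2)=C\CO[Si](C)(C)C(C)(C)C | intermediate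
10 | (2S,3S)-3-{(Z)-4-[(tert-butyldimethylsilyl)oxy]-1-[(4-methoxybenzyl)oxy]but-2-en-2-yl}oxirane-2-carbaldehyde | O=C[C@H]1O[C@H]1/C(COCc2ccc(OC)cc2)=C\CO[Si](C)(C)C(C)(C)C | intermediate
11 | tert-butyl{[(Z)-3-{(2S,3R)-3-[(Z)-2-iodoprop-1-en-1-yl]oxiran-2-yl}-4-[(4-methoxybenzyl)oxy]but-2-en-1-yl]oxy}dimethylsilane | C/C(I)=C/[C@H]1O[C@H]1/C(COCc2ccc(OC)cc2)=C\CO[Si](C)(C)C(C)(C)C | intermediate
12 | (Z)-3-{(2S,3R)-3-[(Z)-2-iodoprop-1-en-1-yl]oxiran-2-yl}-4-[(4-methoxybenzyl)oxy]but-2-en-1-ol | C/C(I)=C/[C@H]1O[C@H]1/C(COCc2ccc(OC)cc2)=C\CO | intermediate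
13 | (Z)-3-{(2S,3R)-3-[(Z)-2-iodoprop-1-en-1-yl]oxiran-2-yl}-4-[(4-methoxybenzyl)oxy]but-2-enal (fragment 1) | C/C(I)=C/[C@H]1O[C@H]1/C(COCc2ccc(OC)cc2)=C\C=O | intermediate
14 | (S)-but-3-ene-1,2-diol | C=C[C@H](O)CO | starting material
15 | (S)-1-iodobut-3-en-2-ol | C=C[C@H](O)CI | intermediate
16 | (S)-triethyl[(1-iodobut-3-en-2-yl)oxy]silane | C=C[C@H](O[Si](CC)(CC)CC)CI | intermediate
17 | (R)-triethyl{[1-(4,4,5,5-tetramethyl-1,3,2-dioxaborolan-2-yl)but-3-en-2-yl]oxy}silane | C=C[C@H](O[Si](CC)(CC)CC)CB1OC(C)(C)C(C)(C)O1 | intermediate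
18 | 3-{(1R)-2-(4,4,5,5-tetramethyl-1,3,2-dioxaborolan-2-yl)-1-[(triethylsilyl)oxy]ethyl}-1,2,4-trioxolane (secondary ozonide of 17, epimer mixture at the trioxolane carbon) | C1OC(OO1)[C@H](O[Si](CC)(CC)CC)CB2OC(C)(C)C(C)(C)O2 | intermediate
19 | (R)-3-(4,4,5,5-tetramethyl-1,3,2-dioxaborolan-2-yl)-2-[(triethylsilyl)oxy]propanal | O=C[C@H](O[Si](CC)(CC)CC)CB1OC(C)(C)C(C)(C)O1 | intermediate
20 | methyl acrylate | C=CC(=O)OC | starting material
21 | methyl (4R)-3-hydroxy-2-methylidene-5-(4,4,5,5-tetramethyl-1,3,2-dioxaborolan-2-yl)-4-[(triethylsilyl)oxy]pentanoate (C3 epimer mixture) | C=C(C(=O)OC)C(O)[C@H](O[Si](CC)(CC)CC)CB1OC(C)(C)C(C)(C)O1 | intermediate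
22 | methyl (2Z,4R)-2-(bromomethyl)-5-(4,4,5,5-tetramethyl-1,3,2-dioxaborolan-2-yl)-4-[(triethylsilyl)oxy]pent-2-enoate (fragment 2) | COC(=O)/C(CBr)=C/[C@H](O[Si](CC)(CC)CC)CB1OC(C)(C)C(C)(C)O1 | intermediate
23 | open-chain syn hydroxy ester (6S,7S,8R): methyl 2-methylidene ester with C6–OH, C8–OSiEt3, C9–Bpin and the fragment 1 chain on C6 | C/C(I)=C/[C@H]1O[C@H]1/C(COCc2ccc(OC)cc2)=C\[C@H](O)[C@H](C(=C)C(=O)OC)[C@H](O[Si](CC)(CC)CC)CB3OC(C)(C)C(C)(C)O3 | intermediate
24 | (4S,5S)-5-[(Z)-2-{(2S,3R)-3-[(Z)-2-iodoprop-1-en-1-yl]oxiran-2-yl}-3-[(4-methoxybenzyl)oxy]prop-1-en-1-yl]-3-methylidene-4-{(1R)-2-(4,4,5,5-tetramethyl-1,3,2-dioxaborolan-2-yl)-1-[(triethylsilyl)oxy]ethyl}dihydrofuran-2(3H)-one | C/C(I)=C/[C@H]1O[C@H]1/C(COCc2ccc(OC)cc2)=C\[C@@H]3OC(=O)C(=C)[C@@H]3[C@H](O[Si](CC)(CC)CC)CB4OC(C)(C)C(C)(C)O4 | intermediate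
25 | (1(10)Z,2R,3S,4Z,6S,7S,8R)-2,3-epoxy-15-[(4-methoxybenzyl)oxy]-8-[(triethylsilyl)oxy]germacra-1(10),4,11(13)-trien-12,6-olide | C=C1C(=O)O[C@H]2/C=C(/COCc4ccc(OC)cc4)[C@@H]3O[C@@H]3/C=C(C)\C[C@@H](O[Si](CC)(CC)CC)[C@@H]12 | intermediate
26 | (1(10)Z,2R,3S,4Z,6S,7R,8R)-2,3-epoxy-8-hydroxy-15-[(4-methoxybenzyl)oxy]germacra-1(10),4,11(13)-trien-12,6-olide | C=C1C(=O)O[C@H]2/C=C(/COCc4ccc(OC)cc4)[C@@H]3O[C@@H]3/C=C(C)\C[C@@H](O)[C@@H]12 | intermediate
27 | (1R,2S,3S,4Z,6S,7R,8R,10S)-1,10:2,3-diepoxy-8-hydroxy-15-[(4-methoxybenzyl)oxy]germacra-4,11(13)-dien-12,6-olide | C=C1C(=O)O[C@H]2/C=C(/COCc4ccc(OC)cc4)[C@@H]3O[C@@H]3[C@H]3O[C@@]3(C)C[C@@H](O)[C@@H]12 | intermediate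
28 | angelic acid, (Z)-2-methylbut-2-enoic acid | C/C=C(/C)C(=O)O | starting material
29 | (Z)-2-methylbut-2-enoic 2,4,6-trichlorobenzoic anhydride | C/C=C(/C)C(=O)OC(=O)c1c(Cl)cc(Cl)cc1Cl | intermediate
30 | (1R,2S,3S,4Z,6S,7R,8R,10S)-8-angeloyloxy-1,10:2,3-diepoxy-15-[(4-methoxybenzyl)oxy]germacra-4,11(13)-dien-12,6-olide | C=C1C(=O)O[C@H]2/C=C(/COCc4ccc(OC)cc4)[C@@H]3O[C@@H]3[C@H]3O[C@@]3(C)C[C@@H](OC(=O)/C(C)=C\C)[C@@H]12 | intermediate
31 | (1R,2S,3S,4Z,6S,7R,8R,10S)-8-angeloyloxy-1,10:2,3-diepoxy-15-hydroxygermacra-4,11(13)-dien-12,6-olide (CNP0157626.1) | C=C1C(=O)O[C@H]2/C=C(/CO)[C@@H]3O[C@@H]3[C@H]3O[C@@]3(C)C[C@@H](OC(=O)/C(C)=C\C)[C@@H]12 | target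

**Summary**

Total step count: 22. Longest linear sequence: 16 steps (steps 1–10, then 17–22); fragment 2 takes 6 steps (11–16).

The three steps most likely to fail:

Step 18 (key macrocyclisation). The ring closure may lose to oligomerisation, the allylic C2–C3 oxirane may be ionised by zerovalent palladium, or the C9 boronate may protodeboronate in aqueous base. The fallback reverses the order of the two C–C bond formations and closes the ring at C6–C7 instead. It sets out from 12 and 21: intermolecular B-alkyl Suzuki–Miyaura coupling (PdCl2(dppf), AsPh3, Tl2CO3, THF/DMF/H2O, rt, no dilution demand) gives the seco diol methyl (4R,6Z)-3-hydroxy-7-{(2R,3S)-3-[(Z)-4-hydroxy-1-[(4-methoxybenzyl)oxy]but-2-en-2-yl]oxiran-2-yl}-6-methyl-2-methylidene-4-[(triethylsilyl)oxy]hept-6-enoate F1. MnO2 (CH2Cl2, rt) oxidises only the electron-rich C6 allylic alcohol to the enal F2. N-Bromosuccinimide/Me2S transposes the Baylis–Hillman carbinol to the (Z)-allylic bromide F3. Intramolecular indium Barbier allylation at high dilution (In, THF/H2O, then 2-hydroxypyridine, PhMe, 60 °C), a ring closure with precedent for germacranolides, forms C6–C7 and the lactone and comes back to the route at 25.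

Step 8 (α-iodoethylidene Wittig reaction). The cis-epoxy aldehyde may epimerise at C2 under the basic ylide, and the Z/E ratio and conversion may be poor. The fallback builds the Z-haloalkene by cross-coupling instead of olefination. It sets out from 10: Ramirez dibromo-olefination (CBr4, PPh3, Et3N, CH2Cl2, 0 °C) gives tert-butyl{[(Z)-3-[(2S,3R)-3-(2,2-dibromoethenyl)oxiran-2-yl]-4-[(4-methoxybenzyl)oxy]but-2-en-1-yl]oxy}dimethylsilane F4. Palladium-catalysed trans-selective monomethylation (Me2Zn, PdCl2(DPEphos), THF, 0 °C → rt) replaces the bromine trans to C2 and gives the (Z)-2-bromopropenyl oxirane F5 with bromine cis to C2. Copper-catalysed halogen exchange (CuI, NaI, trans-N,N′-dimethylcyclohexane-1,2-diamine, dioxane, 80 °C) then comes back to the route at 11.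

Step 20 (directed epoxidation). Oxygen may be delivered to the wrong face of C1=C10, C4=C5 may compete, or the Lewis-acidic vanadium may open the allylic C2–C3 oxirane. The fallback drops hydroxyl direction and relies on substrate control. It sets out from 26: esterification with 28 under the conditions of step 21 gives the alkene angelate (1(10)Z,2R,3S,4Z,6S,7R,8R)-8-angeloyloxy-2,3-epoxy-15-[(4-methoxybenzyl)oxy]germacra-1(10),4,11(13)-trien-12,6-olide F6. Dimethyldioxirane (acetone, −20 °C) then epoxidises the only electron-rich alkene, C1=C10, from the face anti to the C2–C3 oxirane oxygen and comes back to the route at 30.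

Further compounds
F1 | step 18 | methyl (4R,6Z)-3-hydroxy-7-{(2R,3S)-3-[(Z)-4-hydroxy-1-[(4-methoxybenzyl)oxy]but-2-en-2-yl]oxiran-2-yl}-6-methyl-2-methylidene-4-[(triethylsilyl)oxy]hept-6-enoate (C3 epimer mixture) | C/C(C[C@@H](O[Si](CC)(CC)CC)C(O)C(=C)C(=O)OC)=C/[C@H]1O[C@H]1/C(COCc2ccc(OC)cc2)=C\CO
F2 | step 18 | methyl (4R,6Z)-3-hydroxy-7-{(2R,3S)-3-[(Z)-1-[(4-methoxybenzyl)oxy]-4-oxobut-2-en-2-yl]oxiran-2-yl}-6-methyl-2-methylidene-4-[(triethylsilyl)oxy]hept-6-enoate (C3 epimer mixture) | C/C(C[C@@H](O[Si](CC)(CC)CC)C(O)C(=C)C(=O)OC)=C/[C@H]1O[C@H]1/C(COCc2ccc(OC)cc2)=C\C=O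
F3 | step 18 | methyl (2Z,4R,6Z)-2-(bromomethyl)-7-{(2R,3S)-3-[(Z)-1-[(4-methoxybenzyl)oxy]-4-oxobut-2-en-2-yl]oxiran-2-yl}-6-methyl-4-[(triethylsilyl)oxy]hepta-2,6-dienoate | C/C(C[C@@H](O[Si](CC)(CC)CC)/C=C(\CBr)C(=O)OC)=C/[C@H]1O[C@H]1/C(COCc2ccc(OC)cc2)=C\C=O
F4 | step 8 | tert-butyl{[(Z)-3-[(2S,3R)-3-(2,2-dibromoethenyl)oxiran-2-yl]-4-[(4-methoxybenzyl)oxy]but-2-en-1-yl]oxy}dimethylsilane | BrC(Br)=C[C@H]1O[C@H]1/C(COCc2ccc(OC)cc2)=C\CO[Si](C)(C)C(C)(C)C
F5 | step 8 | tert-butyl{[(Z)-3-{(2S,3R)-3-[(Z)-2-bromoprop-1-en-1-yl]oxiran-2-yl}-4-[(4-methoxybenzyl)oxy]but-2-en-1-yl]oxy}dimethylsilane | C/C(Br)=C/[C@H]1O[C@H]1/C(COCc2ccc(OC)cc2)=C\CO[Si](C)(C)C(C)(C)C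
F6 | step 20 | (1(10)Z,2R,3S,4Z,6S,7R,8R)-8-angeloyloxy-2,3-epoxy-15-[(4-methoxybenzyl)oxy]germacra-1(10),4,11(13)-trien-12,6-olide | C=C1C(=O)O[C@H]2/C=C(/COCc4ccc(OC)cc4)[C@@H]3O[C@@H]3/C=C(C)\C[C@@H](OC(=O)/C(C)=C\C)[C@@H]12
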